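The flask carries a small charge of protic impurity, 1.00 mM against 20 mM of starting material, or 5.00%. The alder and oak runs differ in impurity, yet read 52% and 52% target at 5.00 min. I follow target, [P], against starting material, [A].

common to all: starting material 20 mM

|  | reagent in the second phase | protic impurity | remark | time | volume of the second phase over the first |
|---|---|---|---|---|---|
| alder | 30 mM | 0.50 mM | run made earlier |  |  |
| oak | 30 mM | 0.75 mM | run made earlier |  |  |
| flask | 30.0 mM | 1.00 mM |  | 8.0 min | 0.25 |

| run | time / min | target / % | starting material / % |
|---|---|---|---|
| alder | 1.33 | 21 | 73 |
| alder | 2.50 | 40 | 52 |
| alder | 4.00 | 48 | 36 |
| alder | 5.00 | 52 | 29 |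
| oak | 0.667 | 7 | 86 |
| oak | 1.50 | 28 | 70 |
| oak | 3.00 | 43 | 42 |
| oak | 5.00 | 52 | 26 |

(standard deviation of a reading: 1.5 percentage points)

- in the second phase: reagent in the second phase; everything else is in the first
- charges count per volume of the first phase; a concentration in a rate is the amount of a species over the volume of its own phase; every rate counts per litre of the first phase
- the analysis behind the earlier runs scatters by 1.5 percentage points, standard deviation
- the earlier runs hold the two phases in the same ratio of volumes as the flask asked about

- the target standing at 8.0 min, as a percentage of the starting material charged
- part of the starting material charged that has reacted at 8.0 min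

1. The bench rule says: leave it longer, get more target. But in the alder run the unread part grows from 6.00% to 19.0%.

2. I suppose a second step that uses target with the same reagent. Reagent then cancels: target is used at κ[P]/[A] of the rate it is made, κ being the second rate constant over the first. The symmetric case, κ = 1, is my zero: target would turn at [A] = [P].

3. From 2.50 min to 5.00 min, alder loses 23 percentage points of starting material and gains 12 points of target. With the mean [P]/[A] of that stretch, this reads 0.421 for the turn ratio κ, the [A]/[P] at which target stops rising (a selectivity factor). It is a rough reading.

4. The bench rule ends at that border. Oak at 5.00 min stands at 0.500, still above it. I carry oak's last decay, 0.240 /min, over to the flask, where it leaves an estimated 12.7% of starting material at 8.0 min. With κ I commit to 50.2% target and 87.3% reacted in the flask. My [A]/[P] for the flask is then about 0.253, below κ, so I place it past the turn.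

The forecast gives 48% and 88%, with “a broad target maximum”, so it sits below my target figure and above my reacted figure.

The flask gives 49.2% target and 85.3% reacted.

    reagent in the reaction phase ⇌ reagent in the second phase, rate k1*([reagent in the reaction phase] - [reagent in the second phase]/K1) per volume of the first phase (partition coefficient = 3.10, kL = 0.00520 /s)
    starting material + reagent in the reaction phase → target (k = 0.800 /M/s)
    reagent in the reaction phase + target → over-reacted product (k = 0.340 /M/s)
    starting material + protic impurity → quenched substrate (k = 140 /M/s)

At 1.67 min this flask makes target 5.62 times as fast as it uses it up. At 8.00 min its [A]/[P] is 0.298, below my rough κ, which on that reading puts making at 0.709 of using. The neighbour flask with 5.0 mM of starting material stands at [A]/[P] = 0.0533 at 8.00 min, far below κ, and holds 20.6% target against 58.3% over-reacted product.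

The numbers in the tables are calculated with made-up constants; scatter was added.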